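A small charge came first. The protic impurity in the flask is 2.00% of the solid substrate, and on my guess of one for one, going down from the noon run shifts 2.00% of the charge, less than the 18.0% of solid that the noon run lost by 6.00 h. So I read the noon run as it stood.

- noon: solid substrate 10 mM; reagent 1.05 equiv; protic impurity 0.40 mM; run made earlier
- flask: solid substrate 10 mM; reagent 1.05 equiv; protic impurity 0.200 mM; time 2.5 d

noon run (percent of the solid substrate charged)

| time / h | target / % | dissolved substrate / % | solid substrate / % |
|---|---|---|---|
| 0.500 | 0 | 2.8 | 96.3 |
| 1.50 | 0.1 | 1.6 | 90.5 |
| 3.00 | 0 | 7.0 | 88.9 |
| 4.00 | 0 | 6.7 | 86.6 |
| 6.00 | 2.7 | 8.7 | 82.0 |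

(scatter of a reading: 1 percentage point)

- as a solid, counted per litre of solution: solid substrate
- what was read earlier has a scatter of 1 percentage point, one standard deviation
- at the start none of the solid substrate is in solution
- dissolved substrate means what is dissolved; the solid is not counted in it
- no earlier run changes the charge of protic impurity; that part of a forecast is a guess

* the target standing at 2.5 d, as a percentage of the solid substrate charged
* concentration of dissolved substrate in solution at 2.5 d, in percent of saturation

How much of what leaves the solid stands as target? At the last noon reading it was 15.0%: this is the target share, target standing divided by solid lost (the selectivity on converted solid). It is rough, since the target reading of 2.7% carries a scatter of 1 percentage point and target had read 0% at 4.00 h, so holding the share steady was a guess of mine.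

How much solid leaves by 2.5 d? At the noon pace the charge lasts 1.39 d, shorter than that, so I took the whole charge as lost and, on that guess, reckoned a target of 15.0% of the charge. Dissolved substrate stood at 8.7% with no plateau in the readings, so I read no saturation from them.

The forecast differs. It gave 75% and 50%, a target 5.00 times mine, reading the slow start thus: “That looks like an induction period set by the protic impurity”.

The flask gave 15.5% and 75.2%.

    solid substrate + protic impurity → quenched substrate (k = 0.0960 /M/s)
    2 reagent → self-condensation product (k = 7.50 × 10⁻⁴ /M/s)
    dissolved substrate + target → side product (k = 0.00110 /M/s)
    solid substrate ⇌ dissolved substrate, rate k4*(cs4 - [dissolved substrate]) while solid is left; crystals form when [dissolved substrate] > cs4 (solubility = 4.70 mM, k = 1.40 × 10⁻⁵ /s)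
    dissolved substrate + reagent → target (k = 0.00130 /M/s)

The nearness of my figure is no check, for two things differed: at 2.50 d the flask still held 33.2% as solid, and its target share was 23.2%, not 15.0%. Target, standing at 15.5%, was then made 1.08 times as fast as it was used up. The same flask read at 6.0 d kept 0.261% of its solid, and its target share was 8.64%, with side product (each counted as two) at 47.0% and target at 8.62%.

(All runs come from a simulation for an exercise.)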